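All runs were generated by integration with constants of no real substance; noise was put on by code.

The easy step is a subtraction: in the cedar run, substrate plus target fall short of the charge by 1.80 % at 3.00 min and by 4.60 % at 5.00 min.

| flask | substrate | reagent in the second phase | remark | time | volume of the second phase over the first |
|---|---|---|---|---|---|
| cedar | 0.050 M | 3.6 equiv | run made earlier |  |  |
| flask | 0.050 M | 1.80 equiv |  | 50 min | 0.25 |

- cedar (time / min: substrate / %, target / %): 0.417: 99.1, 1.5; 0.667: 97.2, 2.3; 1.00: 94.5, 4.9; 1.33: 91.7, 8.4; 2.00: 84.6, 14.9; 3.00: 74.6, 23.6; 5.00: 57.6, 37.8

(readings scatter by 0.3 percentage points)

- in the second phase: reagent in the second phase; everything else is in the first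
- charges count per volume of the first phase; a concentration in a rate is the amount of a species over the volume of its own phase; every rate counts per litre of the first phase
- the earlier runs were read with a standard deviation of 0.3 percentage points
- the earlier runs hold the two phases in the same ratio of volumes as the flask asked about
- the reaction counts as stopped when no species that holds the substrate changes by six tenths of a point or more over the second half of the time

- at 50 min, what has stopped the reaction, if anything has (forward and back rates have come level / it is still moving / all of the substrate has reacted)
- share of the substrate used up at 50 min
- target at 50 min, in percent of the substrate charged

We read this gap, small so early in the cedar run, as a leak from target and reckon it on. Between those two cedar readings the gap grows by 2.8 percentage points while target averages 30.7 %, so target leaks away at a read 0.0456 min⁻¹. The time in which this leak by itself would halve target we call the leak life, 15.2 min.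

Now turn the question round: for the flask to have stopped by 50 min, substrate would have to stay within the stopping margin over the second half. We scale the late cedar slope in proportion to reagent, which one run cannot test, and get 0.0647 min⁻¹ for the flask. Substrate then falls 16 points in that half, so we say it is still moving. The leak life is shorter than 50 min, and a one-way leak leaves target at 21.3 %.

The forecast, well above our figure for target, says it is still moving, with 86 % used up (77 % to 94 %) and target at 53 % (40 % to 59 %): “Substrate is still falling, so the reaction is still moving”.

The flask gives: it is still moving, 89.4 % used up, target 41.3 %.

    reagent in the reaction phase ⇌ reagent in the second phase, rate k1*([reagent in the reaction phase] - [reagent in the second phase]/K1) per volume of the first phase (partition coefficient = 0.520, kL = 0.00210 s⁻¹)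
    substrate + reagent in the reaction phase → target (k = 0.0150 M⁻¹ s⁻¹)
    target ⇌ isomer of the product (K = 1.60, k = 7.40 × 10⁻⁴ s⁻¹)

The flask has not come to rest: substrate fell 17 points over the second half, and target stands 20 points above our one-way figure. Taken both ways with 1.6, the leak life becomes a relaxation half-life of 9.35 min. The neighbour read at 3.0 h, 13.9 such half-lives later, holds target 38.5 % and isomer of the product 61.4 %. Ten times the time still takes the flask's conversion to >99.9 %, lowers target by 2.8 points to 38.5 %, and raises isomer of the product by 13 points to 61.5 %.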